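**Retrosynthetic overview**
- The target comes from the bicyclic diol by DMAP acylation of its secondary carbinol with 4-methoxybenzoyl chloride (last step).
- The seven-membered ring is formed last, by ring-closing metathesis of a vinyl ketone and a methallyl carbinol held trans on the cyclopentane.
- The tertiary isopropyl carbinol comes from isopropylcerium addition to the cyclopentanone; the vinyl ketone is unmasked from a 1-methoxyallenyl group.
- Key disconnection: the quaternary C–C(=O) bond is made by conjugate addition of an acryloyl anion equivalent (1-methoxyallenyl metal) to 3-methylcyclopent-2-enone, with the enolate trapped in an anti aldol by 3-methylbut-3-enal. This sets three stereocentres in one operation.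
- The five-membered ring is bought intact; the aldehyde comes from 3-methylbut-3-en-1-ol.

Assumption: the (R,R) ligand is taken to be the enantiomer that delivers the allenyl group to the Si face of C3 of the enone; if the sense of induction proves opposite, its (S,S) mirror image is used with nothing else changed.

**Step 1**
Reactants: 1 3-methylbut-3-en-1-ol
Product: 2 3-methylbut-3-enal
Conditions: Dess–Martin periodinane, NaHCO3, CH2Cl2, 0 °C, 30 min; filtered cold and used at once as a solution
Reagents that add atoms: none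
Why: Dess–Martin oxidation stops at the aldehyde and the bicarbonate buffer keeps the β,γ-unsaturated aldehyde from isomerising into conjugation; no stereocentre is formed.

**Step 2**
Reactants: 3 methoxyallene (1-methoxypropa-1,2-diene); 4 3-methylcyclopent-2-en-1-one; 2 3-methylbut-3-enal
Product: 8 (2S,3S)-2-[(1S)-1-hydroxy-3-methylbut-3-en-1-yl]-3-(1-methoxypropa-1,2-dien-1-yl)-3-methylcyclopentan-1-one, via 1-methoxyallenyllithium 5 (not isolated), via 1-methoxyallenyl(dimethyl)alane 6 (not isolated), via dimethylaluminium enolate 7 (not isolated)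
Conditions: 3, n-BuLi, Et2O, −40 °C; Me2AlCl, −40 °C; then 4, copper thiophene-2-carboxylate (10 mol %), (R,R)-L1 (11 mol %; L1 = N,N-bis[1-(naphthalen-2-yl)ethyl]-P,P-diphenylphosphinous amide), Et2O, −30 to −10 °C; then 2, −78 °C; aq. potassium sodium tartrate
Reagents that add atoms: none
Why: Proposed new method: 1-methoxyallenyllithium, the classical acryloyl anion equivalent that reacts at its oxygen-bearing carbon, is turned into the alkenyl-type alane 6, whose sp2 group the chiral copper–phosphinamine catalyst transfers to the Si face of C3 of 4 (closest known reaction type: copper-catalysed enantioselective conjugate addition of alkenyl(dimethyl)alanes, made from alkenyllithiums and Me2AlCl, to 3-methylcycloalkenones with formation of quaternary centres), and the regiodefined aluminium (E)-enolate 7 then adds to 2 through a Zimmerman–Traxler aldol transition state on the face anti to the bulkier allenyl ether group, which sets the 2,3-trans ring relationship and the anti (1S) carbinol.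

**Step 3**
Reactants: 8 (2S,3S)-2-[(1S)-1-hydroxy-3-methylbut-3-en-1-yl]-3-(1-methoxypropa-1,2-dien-1-yl)-3-methylcyclopentan-1-one
Product: 10 1-[(1S,2S,3R)-3-hydroxy-2-[(1S)-1-hydroxy-3-methylbut-3-en-1-yl]-1-methyl-3-(propan-2-yl)cyclopentyl]prop-2-en-1-one, via tertiary carbinol allenyl ether 9 (not isolated)
Conditions: iPrMgCl, anhydrous CeCl3, THF, −78 to −40 °C; then 1 M aq. HCl, THF, 0 °C, 30 min
Reagents that add atoms: isopropylmagnesium chloride, CC(C)[Mg]Cl; water, O
Why: Organocerium (Imamoto) 1,2-addition avoids enolisation, reduction and retro-aldol of the hindered β-hydroxy ketone and attacks the carbonyl face anti to the adjacent C2 side chain, which sets the tertiary carbinol with OH cis to that side chain, and the acid work-up hydrolyses the 1-alkoxyallene to the vinyl ketone, the standard unmasking of this acyl anion equivalent.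

**Step 4**
Reactants: 10 1-[(1S,2S,3R)-3-hydroxy-2-[(1S)-1-hydroxy-3-methylbut-3-en-1-yl]-1-methyl-3-(propan-2-yl)cyclopentyl]prop-2-en-1-one
Product: 11 (3R,3aS,4S,8aS)-3,4-dihydroxy-6,8a-dimethyl-3-(propan-2-yl)-2,3,3a,4,5,8a-hexahydroazulen-8(1H)-one
Conditions: second-generation Hoveyda–Grubbs catalyst RuCl2(H2IMes)(=CH-C6H4-2-OiPr) (10 mol %), toluene (0.005 M), 80 °C, argon sparge
Reagents that add atoms: none
Why: Ring-closing olefin metathesis between the vinyl ketone and the 1,1-disubstituted alkene closes the trisubstituted cycloheptenone with loss of ethylene; the two tethers are trans on the cyclopentane, so the trans ring fusion follows and no stereocentre is touched.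

**Step 5**
Reactants: 11 (3R,3aS,4S,8aS)-3,4-dihydroxy-6,8a-dimethyl-3-(propan-2-yl)-2,3,3a,4,5,8a-hexahydroazulen-8(1H)-one; 12 4-methoxybenzoyl chloride
Product: 13 (3R,3aS,4S,8aS)-3-hydroxy-6,8a-dimethyl-8-oxo-3-(propan-2-yl)-1,2,3,3a,4,5,8,8a-octahydroazulen-4-yl 4-methoxybenzoate
Conditions: 12, Et3N, DMAP (0.2 equiv), CH2Cl2, 0 °C to rt
Reagents that add atoms: none
Why: DMAP-catalysed acylation (nucleophilic catalysis) esterifies the secondary alcohol with retention, while the tertiary isopropyl carbinol is too hindered to react.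

**Compound list**
1 | 3-methylbut-3-en-1-ol | CC(=C)CCO | starting material
2 | 3-methylbut-3-enal | CC(=C)CC=O | intermediate
3 | methoxyallene (1-methoxypropa-1,2-diene) | COC=C=C | starting material
4 | 3-methylcyclopent-2-en-1-one | CC1=CC(=O)CC1 | starting material
5 | (1-methoxypropa-1,2-dien-1-yl)lithium | [Li]C(OC)=C=C | intermediate
6 | (1-methoxypropa-1,2-dien-1-yl)dimethylalumane | COC(=C=C)[Al](C)C | intermediate
7 | dimethylaluminium (3S)-3-(1-methoxypropa-1,2-dien-1-yl)-3-methylcyclopent-1-en-1-olate | C=C=C(OC)[C@@]1(C)CCC(O[Al](C)C)=C1 | intermediate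
8 | (2S,3S)-2-[(1S)-1-hydroxy-3-methylbut-3-en-1-yl]-3-(1-methoxypropa-1,2-dien-1-yl)-3-methylcyclopentan-1-one | C=C=C(OC)[C@@]1(C)CCC(=O)[C@@H]1[C@@H](O)CC(C)=C | intermediate
9 | (1R,2S,3S)-2-[(1S)-1-hydroxy-3-methylbut-3-en-1-yl]-3-(1-methoxypropa-1,2-dien-1-yl)-3-methyl-1-(propan-2-yl)cyclopentan-1-ol | C=C=C(OC)[C@@]1(C)CC[C@@](O)(C(C)C)[C@@H]1[C@@H](O)CC(C)=C | intermediate
10 | 1-[(1S,2S,3R)-3-hydroxy-2-[(1S)-1-hydroxy-3-methylbut-3-en-1-yl]-1-methyl-3-(propan-2-yl)cyclopentyl]prop-2-en-1-one | C=CC(=O)[C@@]1(C)CC[C@@](O)(C(C)C)[C@@H]1[C@@H](O)CC(C)=C | intermediate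
11 | (3R,3aS,4S,8aS)-3,4-dihydroxy-6,8a-dimethyl-3-(propan-2-yl)-2,3,3a,4,5,8a-hexahydroazulen-8(1H)-one | O[C@H]1CC(C)=CC(=O)[C@@]2(C)CC[C@@](O)(C(C)C)[C@H]12 | intermediate
12 | 4-methoxybenzoyl chloride | COc1ccc(cc1)C(Cl)=O | starting material
13 | (3R,3aS,4S,8aS)-3-hydroxy-6,8a-dimethyl-8-oxo-3-(propan-2-yl)-1,2,3,3a,4,5,8,8a-octahydroazulen-4-yl 4-methoxybenzoate | COc1ccc(C(=O)O[C@H]2CC(C)=CC(=O)[C@@]3(C)CC[C@@](O)(C(C)C)[C@H]23)cc1 | target

**Totals**
Total step count: 5. Longest linear sequence: 5 steps (1 → 2 → 8 → 10 → 11 → 13).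

**Steps most likely to fail, with fallbacks**

Step 2. The catalytic transfer of the 1-methoxyallenyl group to a β,β-disubstituted enone may be slow or poorly enantioselective, and the aldehyde may isomerise before the aldol. The fallback sets out from 3 and 4 and comes back at 8. Compound 5 (from 3 and n-BuLi) is converted with CuBr·SMe2 into the achiral cuprate Li[Cu(C(OCH3)=C=CH2)2]. This adds to 4 in THF at −78 °C in the presence of Me3SiCl to give the racemic silyl enol ether 3-(1-methoxypropa-1,2-dien-1-yl)-3-methyl-1-(trimethylsilyloxy)cyclopent-1-ene F1. MeLi cleaves F1 to the racemic lithium 3-(1-methoxypropa-1,2-dien-1-yl)-3-methylcyclopent-1-en-1-olate F2, which is treated with 2 at −78 °C in the same anti aldol. The racemic aldol is resolved by preparative chromatography on an amylose tris(3,5-dimethylphenylcarbamate) phase into 8 and its mirror image (2R,3R)-2-[(1R)-1-hydroxy-3-methylbut-3-en-1-yl]-3-(1-methoxypropa-1,2-dien-1-yl)-3-methylcyclopentan-1-one F3, which is discarded.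

Step 3. The isopropyl reagent may enolise the ketone, trigger retro-aldol, or attack the wrong face of the flexible monocycle. The fallback sets out from 8 and comes back at 11, and makes the addition on the rigid bicycle instead. Compound 8 is first hydrolysed with dilute aqueous HCl to 1-[(1S,2S)-2-[(1S)-1-hydroxy-3-methylbut-3-en-1-yl]-1-methyl-3-oxocyclopentyl]prop-2-en-1-one F4. F4 is ring-closed with RuCl2(H2IMes)(=CH-C6H4-2-OiPr) to (3aS,4S,8aS)-4-hydroxy-6,8a-dimethyl-1,2,3a,4,5,8a-hexahydroazulene-3,8-dione F5. Isopropylcerium dichloride (from iPrMgCl and CeCl3, THF, −78 °C) should then add only to the cyclopentanone carbonyl, because the enone carbonyl is conjugated and neopentylic, and from the face opposite the angular methyl, giving 11.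

Step 4. The electron-poor vinyl ketone may oligomerise or fail to close onto the 1,1-disubstituted alkene. The fallback sets out from 10 and comes back at 11. Luche reduction (NaBH4, CeCl3·7H2O, MeOH, −78 °C) gives the allylic alcohol (1R,2S,3S)-2-[(1S)-1-hydroxy-3-methylbut-3-en-1-yl]-3-(1-hydroxyprop-2-en-1-yl)-3-methyl-1-(propan-2-yl)cyclopentan-1-ol F6 as a mixture of carbinol epimers. The more reactive allylic alcohol undergoes metathesis with the second-generation Grubbs catalyst RuCl2(H2IMes)(PCy3)(=CHPh) in CH2Cl2 at 40 °C to (3R,3aS,4S,8aS)-6,8a-dimethyl-3-(propan-2-yl)-1,2,3,3a,4,5,8,8a-octahydroazulene-3,4,8-triol F7. MnO2 in CH2Cl2 then oxidises only the allylic alcohol to give 11.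

**Further compounds**
F1 | step 2 | 3-(1-methoxypropa-1,2-dien-1-yl)-3-methyl-1-(trimethylsilyloxy)cyclopent-1-ene (racemic) | C=C=C(OC)C1(C)CCC(O[Si](C)(C)C)=C1
F2 | step 2 | lithium 3-(1-methoxypropa-1,2-dien-1-yl)-3-methylcyclopent-1-en-1-olate (racemic) | C=C=C(OC)C1(C)CCC(O[Li])=C1
F3 | step 2 | (2R,3R)-2-[(1R)-1-hydroxy-3-methylbut-3-en-1-yl]-3-(1-methoxypropa-1,2-dien-1-yl)-3-methylcyclopentan-1-one | C=C=C(OC)[C@]1(C)CCC(=O)[C@H]1[C@H](O)CC(C)=C
F4 | step 3 | 1-[(1S,2S)-2-[(1S)-1-hydroxy-3-methylbut-3-en-1-yl]-1-methyl-3-oxocyclopentyl]prop-2-en-1-one | C=CC(=O)[C@@]1(C)CCC(=O)[C@@H]1[C@@H](O)CC(C)=C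
F5 | step 3 | (3aS,4S,8aS)-4-hydroxy-6,8a-dimethyl-1,2,3a,4,5,8a-hexahydroazulene-3,8-dione | O[C@H]1CC(C)=CC(=O)[C@@]2(C)CCC(=O)[C@H]12
F6 | step 4 | (1R,2S,3S)-2-[(1S)-1-hydroxy-3-methylbut-3-en-1-yl]-3-(1-hydroxyprop-2-en-1-yl)-3-methyl-1-(propan-2-yl)cyclopentan-1-ol (both carbinol epimers) | C=CC(O)[C@@]1(C)CC[C@@](O)(C(C)C)[C@@H]1[C@@H](O)CC(C)=C
F7 | step 4 | (3R,3aS,4S,8aS)-6,8a-dimethyl-3-(propan-2-yl)-1,2,3,3a,4,5,8,8a-octahydroazulene-3,4,8-triol (both C8 epimers) | O[C@H]1CC(C)=CC(O)[C@@]2(C)CC[C@@](O)(C(C)C)[C@H]12
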